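The numbers in the tables are calculated with made-up constants; noise was put on by code.

Two chemists dispute two flasks.

all flasks: gas 0.77 mM (held)

| charge | substrate | temperature | remark | time |
|---|---|---|---|---|
| Sunday's | 7 mM | 25 °C | run made earlier |  |
| Saturday's | 8.8 mM | 45 °C | run made earlier |  |
| alpha | 8.0 mM |  | at 30 °C throughout | 6.0 h |
| theta | 12 mM |  | at 60 °C until 2.0 h, from then on at 30 °C | 6.0 h |

| run | time / h | ring / % | substrate / % |
|---|---|---|---|
| Sunday's | 2.00 | 2.0 | 63.0 |
| Sunday's | 3.00 | 1.2 | 46.3 |
| Sunday's | 5.00 | 5.4 | 20.9 |
| Sunday's | 8.00 | 7.7 | 5.5 |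
| Sunday's | 12.0 | 11.1 | 0.8 |
| Sunday's | 15.0 | 16.2 | 1.7 |
| Sunday's | 25.0 | 20.4 | 1.4 |
| Saturday's | 0.500 | 2.5 | 70.1 |
| Saturday's | 1.33 | 5.9 | 28.0 |
| Saturday's | 3.00 | 14.0 | 2.7 |
| Saturday's | 4.00 | 18.3 | 1.0 |
| Saturday's | 5.00 | 17.9 | 2.0 |
| Saturday's | 6.00 | 20.4 | 0 |
| Saturday's | 8.00 | 24.1 | 0 |

(each reading ± 1 percentage point)

- which of the two ends with the higher amount of ring, in percent of the substrate charged ("neither" if they lie within 2 percentage points) (alpha / theta / neither)
- ring at the end, in percent of the substrate charged, alpha
- ring at the end, in percent of the substrate charged, theta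

- percentages count the substrate that a species holds: one open dimer counts as two
- at the start none of activator is dissolved
- what may be going on: substrate + activator -> activated form; activated form -> ring; substrate + activated form -> open dimer; gas <-> activator

On the proposed steps, ring comes from the activated form, an intermediate that sits in the flask as a pool and empties into ring like a tank through an outlet. Sunday's run times that outlet. At 12.0 h the substrate reads 0.8% and ring 11.1%; at 25.0 h ring reads 20.4%. I take the pool as what ring has still to gain, up to a ceiling of 24.1% of the charge, the highest ring read in either run. That gives 10.3 h, the time in which the pool falls by a factor e: the drain time. It is a reading with scatter. A higher ceiling would lengthen it, and I expect 30 °C to shorten it against Sunday's 25 °C, so I use it as it stands for the cool hours.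

The first chemist counts shares: substrate also eats the pool to make open dimer, and alpha is charged with 8.0 mM against theta's 12 mM, so alpha should save more for ring. The second counts the clock: alpha's 6.0 h is 0.583 drain times, so even a pool full from the start hands over a fraction 44.0%, which is 10.6% of the charge at that ceiling. Theta gets 2.0 h at 60 °C, and Saturday's cooler flask already read 14.0% at 3.00 h. I side with the second: I expect alpha below that figure and theta near Saturday's, more than alpha.

The forecast also says theta, with alpha at 8%, under my estimate, and theta at 19%, above my estimate, on the ground that “a pool of activated form is draining slowly”.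

The flasks give theta: alpha 8.79%, theta 16.1%.

    substrate + activator → activated form (k = 61.0 M⁻¹ min⁻¹, Ea = 61.0 kJ mol⁻¹)
    activated form → ring (k = 0.0440 min⁻¹, Ea = 90.0 kJ mol⁻¹)
    substrate + activated form → open dimer (k = 34.0 M⁻¹ min⁻¹, Ea = 70.0 kJ mol⁻¹)
    gas ⇌ activator, rate k4*(csat - [activator]) (kL = 0.160 min⁻¹)
    (constants at 60 °C)

Theta's ring is held down mainly because of the open dimer step: theta ends at 16.1% with that step and at 76.6% without it. Alpha's low figure comes from that step and the short run together: alpha ends at 8.79%, against 24.6% without the step and 25.4% in a run ten times as long. At 6.00 h alpha holds 14.8% as activated form, and theta holds 2.25%. Over a further 54.0 h, the drain time leaves 0.0803% in alpha and 0.0122% in theta; the flasks hold 0.0569% and 0.00880%. The first chemist's shares win on that long run: at 60.0 h alpha has 25.4% ring, theta 18.7%.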